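Time is your budget: the flask gets 8.0 h, so count how many halvings of c(left-handed substrate) that must hold. You wanted a quick number, so here is my own reckoning, then your hunch.

| flask | left-handed substrate | right-handed substrate | partner | precatalyst | remark | time |
|---|---|---|---|---|---|---|
| dawn | 0.41 M | 0.41 M | 0.82 M | 2.8 mM | run made earlier |  |
| summer | 0.41 M | 0.41 M | 0.82 M | 4.4 mM | run made earlier |  |
| dusk | 0.41 M | 0.41 M | 1.2 M | 2 mM | run made earlier |  |
| flask | 0.41 M | 0.41 M | 0.820 M | 2.0 mM |  | 8.0 h |

| run | time / h | right-handed substrate / % | left-handed substrate / % | left-handed product / % |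
|---|---|---|---|---|
| dawn | 0.667 | 53 | 33 | 19 |
| dawn | 1.33 | 48 | 12 | 23 |
| dawn | 2.50 | 49 | 5 | 26 |
| dawn | 4.00 | 44 | 1 | 28 |
| dawn | 8.00 | 47 | 0 | 26 |
| summer | 1.50 | 48 | 9 | 31 |
| summer | 3.00 | 47 | 0 | 31 |
| summer | 5.00 | 48 | 1 | 28 |
| summer | 6.00 | 49 | 1 | 26 |
| summer | 8.00 | 47 | 1 | 28 |
| dusk | 1.50 | 47 | 11 | 23 |
| dusk | 3.00 | 49 | 0 | 27 |
| dusk | 5.00 | 45 | 2 | 28 |
| dusk | 6.00 | 52 | 0 | 28 |
| dusk | 8.00 | 48 | 0 | 23 |

(standard deviation of a reading: 2 percentage points)

- catalyst is single-handed; left-handed substrate and right-handed substrate are mirror images of each other, charged as a racemate, each of them at the stated concentration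
- what was read earlier has a scatter of 2 percentage points, one standard deviation

* whether the excess of right-handed substrate over left-handed substrate among what is left of the two reaches 95% by 8.0 h (no / yes)
* the highest excess of right-handed substrate over left-handed substrate among what is left of the two up to 8.0 h

1. Take the racemate as the zero of the scale: c(right-handed substrate) and c(left-handed substrate) start equal, so the excess starts at nothing. In the dawn run the right-handed substrate reads 53% early and 47% at the end, so I treat it as flat and let the ratio grow as the left-handed substrate falls.
2. Reaching 95% takes 5.29 halvings; call this count the halvings needed.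
3. So the flask needs a half-life, averaged over the time allowed, of 1.51 h or shorter.
4. The dawn run, from 1.33 h to 2.50 h, reads a half-life of 0.926 h. If rate follows the precatalyst charge, the flask gets 1.30 h, which is shorter than required.
5. I therefore say yes, with about 97.3% by the end.
6. The forecast says yes and 99%, in its words “the likely outcome is yes”; its top is higher than mine.

The flask answers yes, with 98.9%.

    partner + catalyst + left-handed substrate → catalyst + left-handed product (k = 17.0 M⁻² min⁻¹)
    left-handed product ⇌ right-handed product (k = 0.0110 min⁻¹)
    partner + catalyst + right-handed substrate → catalyst + right-handed product (k = 0.130 M⁻² min⁻¹)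
    precatalyst → catalyst (k = 0.0360 min⁻¹)
    catalyst ⇌ dormant form (K = 0.360, k = 0.0580 min⁻¹)

The flask reaches the wanted excess at 5.42 h, and at 8.00 h its ratio counts 7.51 halvings against the 5.29 needed. The dawn run's reading at 4.00 h counts 5.46, though its 1% of left-handed substrate carries a scatter of 2 percentage points. In the flask, the left-handed substrate's half-life by its own step, 1.2 h at 8.00 h, is short against 8.0 h. Its rate constant stands 131 times that of the right-handed substrate (the selectivity factor), and 96% of the charged right-handed substrate remains at the end.

The earlier runs and the new flask are calculated for an exercise.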